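**Retrosynthetic overview**

1. Ring A (C4a–C5–C6–C7–C8–C8a) is cut at C8a–C8 and C5–C6 into a 2-methoxy-3-formyl-γ-pyranone (ring B, carrying both electrophilic carbons) and a dihydroxyacetone unit C6–C7(=O)–C8, used as the chiral enamine of its acetonide. This [3+3] α,α′-annulation builds ring A and sets C5, C6 and C8 in one operation.
2. Enabling feature: C8a is the β-carbon of the vinylogous ester O1–C8a=C4a–C4=O and C5 sits on C4a, so the pair is a 1,3-dielectrophile. C6 and C8 flank the oxygenated C7 and carry cis (diaxial) oxygens, so they are the α,α′-carbons of a ketone whose two oxygens can be tied in a 1,3-dioxane.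
3. After the key step, hydride reduction at C7 gives an all-cis 5,6,7,8-tetraoxygenated ring A. The catechol of the second chromone is then attached by two SN2 etherifications with inversion (C5–O first, then C7–O, closing the seven-membered benzodioxepine bridge), which converts all-cis into the alternating pattern of the target.
4. Ring order: pyranone B (from triacetic acid lactone), then carbocycle A with a temporary dioxane ring (key step), then the benzodioxepine bridge. The 6,7-dihydroxychromone is made separately and the acetonide is removed last.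

Key step: step 5

Remark: ring atoms are numbered as in 5,6,7,8-tetrahydrochromone throughout. The (2S,5S) amine is chosen on the assumption that the electrophile enters the enamine face anti to the neighbouring pyrrolidine methyl group, the usual steric model for C2-symmetric 2,5-dimethylpyrrolidine enamines.

**Route**

Step 1
Reactants: 1 4-hydroxy-6-methyl-2H-pyran-2-one (triacetic acid lactone); 2 1-(chloromethyl)-4-methoxybenzene
Product: 3 4-hydroxy-6-[2-(4-methoxyphenyl)ethyl]-2H-pyran-2-one
Conditions: lithium diisopropylamide (2.5 equiv), THF/DMPU, −78 °C; then 2, −78 → 0 °C; aq. NH4Cl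
Reagents that add atoms: none
Why: Dianion alkylation: the second deprotonation gives the vinylogous carbanion at the 6-methyl group, the most nucleophilic site, which is benzylated by SN2; no stereocenter is formed.

Step 2
Reactants: 3 4-hydroxy-6-[2-(4-methoxyphenyl)ethyl]-2H-pyran-2-one
Product: 4 2-methoxy-6-[2-(4-methoxyphenyl)ethyl]-4H-pyran-4-one
Conditions: MeOSO2CF3 (1.1 equiv), CH2Cl2, 0 °C → rt; then aq. NaHCO3
Reagents that add atoms: methyl trifluoromethanesulfonate, COS(=O)(=O)C(F)(F)F
Why: Under neutral conditions the hard methylating agent should attack the lactone carbonyl oxygen (the most basic site) to give a 2-methoxy-4-hydroxypyrylium ion that loses a proton to the α-methoxy-γ-pyranone, the known regioselective O-methylation of 4-hydroxy-2-pyranones.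

Step 3
Reactants: 4 2-methoxy-6-[2-(4-methoxyphenyl)ethyl]-4H-pyran-4-one
Product: 5 2-methoxy-6-[2-(4-methoxyphenyl)ethyl]-4-oxo-4H-pyran-3-carbaldehyde
Conditions: POCl3, DMF, 0 → 50 °C; then aq. NaOAc (pH 5), 0 °C
Reagents that add atoms: N,N-dimethylformamide, CN(C)C=O; water, O
Why: Vilsmeier–Haack formylation at C3, the ketene-acetal-like carbon that receives electron density from both O1 and the methoxy group; the buffered hydrolysis keeps the liberated dimethylamine protonated so that it should not displace the methoxy group.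

Step 4
Reactants: 6 2,2-dimethyl-1,3-dioxan-5-one; 7 (2S,5S)-2,5-dimethylpyrrolidine
Product: 8 (2S,5S)-1-(2,2-dimethyl-4H-1,3-dioxin-5-yl)-2,5-dimethylpyrrolidine
Conditions: 4 Å molecular sieves, benzene, 40 °C; filter, concentrate, use crude
Reagents that add atoms: none
Why: Enamine condensation of a ketone with a secondary amine; the ketone is Cs-symmetric, so a single enamine can form, and the stereocenters are those of the amine.

Step 5
Reactants: 5 2-methoxy-6-[2-(4-methoxyphenyl)ethyl]-4-oxo-4H-pyran-3-carbaldehyde; 8 (2S,5S)-1-(2,2-dimethyl-4H-1,3-dioxin-5-yl)-2,5-dimethylpyrrolidine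
Product: 11 (5S,6S,8R)-5-hydroxy-6,8-(isopropylidenedioxy)-2-[2-(4-methoxyphenyl)ethyl]-5,6-dihydro-4H-chromene-4,7(8H)-dione, via pyranonyl enamine 9 (not isolated), via bicyclic iminium methoxide 10 (not isolated)
Conditions: 4 Å molecular sieves, MeCN, −20 °C → rt; then AcOH/NaOAc buffer (pH 5), THF/H2O, rt
Reagents that add atoms: water, O
Why: Proposed new method: the enamine carbon adds to C8a of 5 (a vinylogous carbonate carbon activated by both C4=O and the formyl group) and methoxide is expelled (addition–elimination, forming C8–C8a), the iminium loses its axial C6–H to give the less substituted enamine 9, and 9 adds to the formyl carbon (forming C5–C6) to give iminium 10, which is hydrolysed on work-up; the closest known reactions are the Stork α,α′-annulation of ketone enamines with 1,3-dielectrophiles to bicyclo[3.3.1]nonan-9-ones and the addition–elimination of carbon nucleophiles to 2-methoxy-γ-pyranones. Ring A closes by a 6-(enolexo)-exo-trig aldol addition, the first bond being an intermolecular substitution that closes no ring. C8 is set by the C2-symmetric pyrrolidine, whose methyl group next to the nucleophilic carbon blocks one enamine face; C6 is set by the dioxane ring, since only a cis-diaxial 4,6-disubstituted dioxanone can bridge; C5 is set under reversible (retro-aldol) conditions, expected to favour the pseudo-equatorial hydroxyl that hydrogen-bonds to C4=O. The step needs substitution at C8a to precede the aldol addition (the reverse order would lead to the enantiomer) and deprotonation at C6 instead of C8: the first is secured by the irreversible loss of methoxide against the reversible, unproductive addition of an enamine to an aldehyde in an aprotic medium, the second by allylic strain with the 2,5-dimethylpyrrolidine and by the equatorial, non-aligned C8–H bond. Dehydration and enolization of the product are blocked because C6 and C8 are bridgeheads.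

Step 6
Reactants: 11 (5S,6S,8R)-5-hydroxy-6,8-(isopropylidenedioxy)-2-[2-(4-methoxyphenyl)ethyl]-5,6-dihydro-4H-chromene-4,7(8H)-dione
Product: 12 (5S,6S,7S,8S)-5,7-dihydroxy-6,8-(isopropylidenedioxy)-2-[2-(4-methoxyphenyl)ethyl]-5,6,7,8-tetrahydro-4H-chromen-4-one
Conditions: NaBH4, MeOH/CH2Cl2, −40 °C
Reagents that add atoms: none
Why: Hydride reduction of the strained bridging ketone, expected from the carbocycle face (no axial substituent there, 5-OH being equatorial) and not from the face covered by the dioxane ring and its gem-dimethyl group, so that the new 7-OH lies cis to O6 and O8; the vinylogous ester carbonyl C4 is inert to NaBH4 at this temperature.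

Step 7
Reactants: 13 1-(2-hydroxy-4,5-dimethoxyphenyl)ethan-1-one; 14 ethyl 3-phenylpropanoate
Product: 16 6,7-dimethoxy-2-(2-phenylethyl)-4H-chromen-4-one, via diketone 15 (not isolated)
Conditions: NaH (4 equiv), THF, reflux; then conc. HCl, AcOH, 90 °C
Reagents that add atoms: none
Why: Claisen condensation of the acetophenone enolate with the ester gives the 1,3-diketone, which undergoes acid-catalysed cyclodehydration to the chromone (the standard 2-(2-phenylethyl)chromone synthesis).

Step 8
Reactants: 16 6,7-dimethoxy-2-(2-phenylethyl)-4H-chromen-4-one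
Product: 17 6,7-dihydroxy-2-(2-phenylethyl)-4H-chromen-4-one
Conditions: BBr3 (4 equiv), CH2Cl2, −78 °C → rt; then H2O
Reagents that add atoms: none
Why: Lewis-acid cleavage of both aryl methyl ethers by BBr3; the chromone core is stable to these conditions.

Step 9
Reactants: 12 (5S,6S,7S,8S)-5,7-dihydroxy-6,8-(isopropylidenedioxy)-2-[2-(4-methoxyphenyl)ethyl]-5,6,7,8-tetrahydro-4H-chromen-4-one; 17 6,7-dihydroxy-2-(2-phenylethyl)-4H-chromen-4-one
Product: 18 (5R,6R,7S,8S)-7-hydroxy-5-{[6-hydroxy-4-oxo-2-(2-phenylethyl)-4H-chromen-7-yl]oxy}-6,8-(isopropylidenedioxy)-2-[2-(4-methoxyphenyl)ethyl]-5,6,7,8-tetrahydro-4H-chromen-4-one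
Conditions: PPh3, DIAD (slow addition), THF/DMF, 0 °C → rt
Reagents that add atoms: none
Why: Mitsunobu etherification: the betaine should deprotonate the more acidic 7-OH of 17 (para to the chromone carbonyl) and activate the more accessible, pyranone-activated 5-OH of 12 rather than the 7-OH flanked by two bridgeheads; SN2 attack from the open carbocycle face inverts C5, and elimination is impossible because C6 is a bridgehead.

Step 10
Reactants: 18 (5R,6R,7S,8S)-7-hydroxy-5-{[6-hydroxy-4-oxo-2-(2-phenylethyl)-4H-chromen-7-yl]oxy}-6,8-(isopropylidenedioxy)-2-[2-(4-methoxyphenyl)ethyl]-5,6,7,8-tetrahydro-4H-chromen-4-one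
Product: 19 6,8-O-isopropylidene derivative of the target, (5R,6S,7R,8S), with the benzodioxepine bridge closed
Conditions: (cyanomethylene)tributylphosphorane, toluene, 100 °C, 0.005 M
Reagents that add atoms: none
Why: Intramolecular Mitsunobu-type etherification (7-exo-tet): the 6′-phenoxide, held above C7 by the axial C5–O bond, should displace the activated 7-OH from the carbocycle face with inversion, closing the seven-membered 1,5-benzodioxepine ring; elimination is again blocked by the bridgeheads C6 and C8.

Step 11
Reactants: 19 6,8-O-isopropylidene derivative of the target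
Product: 20 (+)-4′-methoxyaquisinenone G
Conditions: AcOH/H2O (4:1), 40 °C
Reagents that add atoms: none
Why: Acid hydrolysis of the strained diaxial acetonide; both aryl ethers are locked in the bridged ring and should survive mild acid, and no stereocenter is touched.

**Compound list**

1 | 4-hydroxy-6-methyl-2H-pyran-2-one | Cc1cc(O)cc(=O)o1 | starting material
2 | 1-(chloromethyl)-4-methoxybenzene | COc1ccc(CCl)cc1 | starting material
3 | 4-hydroxy-6-[2-(4-methoxyphenyl)ethyl]-2H-pyran-2-one | COc1ccc(CCc2cc(O)cc(=O)o2)cc1 | intermediate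
4 | 2-methoxy-6-[2-(4-methoxyphenyl)ethyl]-4H-pyran-4-one | COc1ccc(CCc2cc(=O)cc(OC)o2)cc1 | intermediate
5 | 2-methoxy-6-[2-(4-methoxyphenyl)ethyl]-4-oxo-4H-pyran-3-carbaldehyde | COc1ccc(CCc2cc(=O)c(C=O)c(OC)o2)cc1 | intermediate
6 | 2,2-dimethyl-1,3-dioxan-5-one | CC1(C)OCC(=O)CO1 | starting material
7 | (2S,5S)-2,5-dimethylpyrrolidine | C[C@H]1CC[C@H](C)N1 | starting material
8 | (2S,5S)-1-(2,2-dimethyl-4H-1,3-dioxin-5-yl)-2,5-dimethylpyrrolidine | C[C@H]1CC[C@H](C)N1C1=COC(C)(C)OC1 | intermediate
9 | 2-{(4S)-5-[(2S,5S)-2,5-dimethylpyrrolidin-1-yl]-2,2-dimethyl-4H-1,3-dioxin-4-yl}-6-[2-(4-methoxyphenyl)ethyl]-4-oxo-4H-pyran-3-carbaldehyde | COc1ccc(CCc2cc(=O)c(C=O)c(o2)[C@H]2OC(C)(C)OC=C2N2[C@@H](C)CC[C@@H]2C)cc1 | intermediate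
10 | C7 iminium ion of 11 with (2S,5S)-2,5-dimethylpyrrolidine, methoxide salt | COc1ccc(CCc2cc(=O)c3c(o2)[C@H]4OC(C)(C)O[C@H](C4=[N+]5[C@@H](C)CC[C@@H]5C)[C@H]3O)cc1.C[O-] | intermediate
11 | (5S,6S,8R)-5-hydroxy-6,8-(isopropylidenedioxy)-2-[2-(4-methoxyphenyl)ethyl]-5,6-dihydro-4H-chromene-4,7(8H)-dione | COc1ccc(CCc2cc(=O)c3c(o2)[C@H]4OC(C)(C)O[C@H](C4=O)[C@H]3O)cc1 | intermediate
12 | (5S,6S,7S,8S)-5,7-dihydroxy-6,8-(isopropylidenedioxy)-2-[2-(4-methoxyphenyl)ethyl]-5,6,7,8-tetrahydro-4H-chromen-4-one | COc1ccc(CCc2cc(=O)c3c(o2)[C@H]4OC(C)(C)O[C@H]([C@@H]4O)[C@H]3O)cc1 | intermediate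
13 | 1-(2-hydroxy-4,5-dimethoxyphenyl)ethan-1-one | CC(=O)c1cc(OC)c(OC)cc1O | starting material
14 | ethyl 3-phenylpropanoate | CCOC(=O)CCc1ccccc1 | starting material
15 | 1-(2-hydroxy-4,5-dimethoxyphenyl)-5-phenylpentane-1,3-dione | O=C(CCc1ccccc1)CC(=O)c1cc(OC)c(OC)cc1O | intermediate
16 | 6,7-dimethoxy-2-(2-phenylethyl)-4H-chromen-4-one | COc1cc2oc(CCc3ccccc3)cc(=O)c2cc1OC | intermediate
17 | 6,7-dihydroxy-2-(2-phenylethyl)-4H-chromen-4-one | Oc1cc2oc(CCc3ccccc3)cc(=O)c2cc1O | intermediate
18 | (5R,6R,7S,8S)-7-hydroxy-5-{[6-hydroxy-4-oxo-2-(2-phenylethyl)-4H-chromen-7-yl]oxy}-6,8-(isopropylidenedioxy)-2-[2-(4-methoxyphenyl)ethyl]-5,6,7,8-tetrahydro-4H-chromen-4-one | COc1ccc(CCc2cc(=O)c3c(o2)[C@H]4OC(C)(C)O[C@H]([C@@H]4O)[C@@H]3Oc2cc5oc(CCc6ccccc6)cc(=O)c5cc2O)cc1 | intermediate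
19 | 6,8-O-isopropylidene derivative of the target, (5R,6S,7R,8S) | COc1ccc(CCc2cc(=O)c3c(o2)[C@H]4OC(C)(C)O[C@H]([C@H]4Oc2cc5c(=O)cc(CCc6ccccc6)oc5cc2O7)[C@@H]37)cc1 | intermediate
20 | (+)-4′-methoxyaquisinenone G, (5R,6S,7R,8S) | COc1ccc(CCc2cc(=O)c3c(o2)[C@@H](O)[C@@H]2Oc4cc5c(=O)cc(CCc6ccccc6)oc5cc4O[C@H]3[C@@H]2O)cc1 | target

**Step count and risks**

Total step count: 11. Longest linear sequence: 8 steps (steps 1, 2, 3, 5, 6, 9, 10, 11).

Steps most likely to fail:

1. Step 5 (proposed new method). Enantiocontrol may be lost if the enamine adds to the aldehyde before the substitution at C8a, or if the chiral amine shields the face poorly, and amine liberated early could displace the methoxy group of 5. The fallback sets out from compounds 5 and 6 and uses stepwise, known chemistry. Ketone 6 is converted (Me3SiCl, Et3N) into 2,2-dimethyl-5-(trimethylsilyloxy)-4H-1,3-dioxine F1. A Mukaiyama–Michael addition–elimination of F1 to 5 (ZnCl2 or catalytic trimethylsilyl trifluoromethanesulfonate, CH2Cl2, −78 °C) should give 2-(2,2-dimethyl-5-oxo-1,3-dioxan-4-yl)-6-[2-(4-methoxyphenyl)ethyl]-4-oxo-4H-pyran-3-carbaldehyde F2, which is racemic but configurationally labile at the carbon between the ketone and the pyranone. An (S)-proline-catalysed 6-enolexo intramolecular aldol addition with dynamic kinetic resolution then closes ring A; the amine-sensitive methoxy group is no longer present, and the anti aldol corresponds to the 5,6-cis product. The fallback comes back to the route at compound 11.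

2. Step 10. Displacement at C7 may be too slow (a carbinol flanked by two oxygenated bridgeheads), so that activation without substitution or intermolecular etherification takes over. The fallback sets out from ketone 11 and replaces the SN2 closure by a C–O coupling with retention. Mitsunobu etherification of 11 with 6-bromo-7-hydroxy-2-(2-phenylethyl)-4H-chromen-4-one F3 (from commercial 1-(5-bromo-2,4-dihydroxyphenyl)ethanone and 14 under the conditions of step 7) should give (5R,6S,8R)-5-{[6-bromo-4-oxo-2-(2-phenylethyl)-4H-chromen-7-yl]oxy}-6,8-(isopropylidenedioxy)-2-[2-(4-methoxyphenyl)ethyl]-5,6-dihydro-4H-chromene-4,7(8H)-dione F4. With the carbocycle face now blocked by the axial aryloxy group, NaBH4 should attack C7 from the dioxane face and give the (5R,6R,7R,8S)-7-hydroxy compound F5, whose 7-OH is syn to the aryloxy group. Intramolecular Pd-catalysed etherification (Pd(OAc)2, a bulky biaryl di-tert-butylphosphine, Cs2CO3, toluene, 90 °C) then closes the benzodioxepine with retention at C7 and comes back to the route at compound 19.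

3. Step 9. The etherification may go astray through poor discrimination between the two phenols of 17 or the two hydroxyls of 12, or through capture of the phosphine reagent by the catechol. The fallback sets out from diol 12 and separates activation from substitution. The pyranone-activated 5-OH is converted selectively (MsCl, Et3N, LiCl, CH2Cl2) into the 5-chloro analogue of 12 (C5 epimer mixture) F6. Compound 17 is then alkylated as its mono-potassium salt (K2CO3, DMF, rt); the more acidic 7-OH is deprotonated first, and the phenoxide should enter C5 from the unhindered face anti to O6. The fallback comes back to the route at compound 18.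

Further compounds
F1 | step 5 | 2,2-dimethyl-5-(trimethylsilyloxy)-4H-1,3-dioxine | CC1(C)OCC(O[Si](C)(C)C)=CO1
F2 | step 5 | 2-(2,2-dimethyl-5-oxo-1,3-dioxan-4-yl)-6-[2-(4-methoxyphenyl)ethyl]-4-oxo-4H-pyran-3-carbaldehyde | COc1ccc(CCc2cc(=O)c(C=O)c(o2)C2OC(C)(C)OCC2=O)cc1
F3 | step 10 | 6-bromo-7-hydroxy-2-(2-phenylethyl)-4H-chromen-4-one | Oc1cc2oc(CCc3ccccc3)cc(=O)c2cc1Br
F4 | step 10 | (5R,6S,8R)-5-{[6-bromo-4-oxo-2-(2-phenylethyl)-4H-chromen-7-yl]oxy}-6,8-(isopropylidenedioxy)-2-[2-(4-methoxyphenyl)ethyl]-5,6-dihydro-4H-chromene-4,7(8H)-dione | COc1ccc(CCc2cc(=O)c3c(o2)[C@H]4OC(C)(C)O[C@H](C4=O)[C@@H]3Oc2cc5oc(CCc6ccccc6)cc(=O)c5cc2Br)cc1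
F5 | step 10 | (5R,6R,7R,8S)-5-{[6-bromo-4-oxo-2-(2-phenylethyl)-4H-chromen-7-yl]oxy}-7-hydroxy-6,8-(isopropylidenedioxy)-2-[2-(4-methoxyphenyl)ethyl]-5,6,7,8-tetrahydro-4H-chromen-4-one | COc1ccc(CCc2cc(=O)c3c(o2)[C@H]4OC(C)(C)O[C@H]([C@H]4O)[C@@H]3Oc2cc5oc(CCc6ccccc6)cc(=O)c5cc2Br)cc1
F6 | step 9 | 5-chloro-7-hydroxy-6,8-(isopropylidenedioxy)-2-[2-(4-methoxyphenyl)ethyl]-5,6,7,8-tetrahydro-4H-chromen-4-one (C5 epimer mixture, other centres as in 12) | COc1ccc(CCc2cc(=O)c3c(o2)[C@H]4OC(C)(C)O[C@H]([C@@H]4O)C3Cl)cc1
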